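Everything rests on opening ring B at C1'–C2', C2'–C3' and O–C4'. Ring B is a resorcinol monoester: the ring A aroyloxy oxygen on C4' stands meta to the C2' oxygen, a pattern that a rhodium-catalysed carbonylative (5+1) benzannulation of a 3-acyloxy-1,4-enyne writes directly. In one operation the ring A ester slides from the propargylic carbon to the adjacent alkyne carbon, CO enters as C2', and the arene closes with a free C2' phenol. The precursor is the ring A ester of a terminal propargylic alcohol whose E alkene bears the pentyl chain (future C6') and a benzyl ester (future C1').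

Key step: step 10

Assumption: 10, 18 and 19 are used as racemates because their only stereocentre becomes the sp2 carbon C5' in step 10. One enantiomer is drawn for bookkeeping only, as it is for the transient species 3 and 22.

Step 1
Reactants: 1 methyl dimethoxyacetate; 2 pentylmagnesium bromide
Product: 4 1,1-dimethoxyheptan-2-one, via bromomagnesium hemiketalate 3 (not isolated)
Conditions: 2 (1.05 equiv) added to 1, THF, −78 °C; aq NH4Cl quench at −78 °C
Reagents that add atoms: none
Why: Grignard acylation of an α,α-dialkoxy ester, in which the α-methoxy oxygens chelate magnesium and disfavour loss of methoxide, so adduct 3 should persist until the quench and the ketone should never meet the Grignard reagent.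

Step 2
Reactants: 4 1,1-dimethoxyheptan-2-one; 5 benzyl 2-(diethoxyphosphoryl)acetate
Product: 7 benzyl (E)-3-(dimethoxymethyl)oct-2-enoate, via sodium phosphonate carbanion 6 (not isolated)
Conditions: 5, NaH, THF, 0 °C; then 4, 0 °C → rt
Reagents that add atoms: none
Why: Horner–Wadsworth–Emmons olefination of an activated ketone, where reversible addition of the stabilised carbanion should place the ester trans to the branched, larger dimethoxymethyl group (E), and any minor Z isomer can be removed by chromatography.

Step 3
Reactants: 7 benzyl (E)-3-(dimethoxymethyl)oct-2-enoate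
Product: 8 benzyl (E)-3-formyloct-2-enoate
Conditions: 2 M aq HCl, THF, rt → 40 °C
Reagents that add atoms: water, O
Why: Acid-catalysed acetal hydrolysis that leaves the benzyl ester alone and keeps the more stable geometry with formyl and ester trans, while residual Z material should drain to E by the acid-promoted maleate-to-fumarate type isomerisation of ene-dicarbonyl compounds.

Step 4
Reactants: 8 benzyl (E)-3-formyloct-2-enoate; 9 ethynylmagnesium bromide
Product: 10 rac-benzyl (E)-4-hydroxy-3-pentylhex-2-en-5-ynoate (S enantiomer drawn)
Conditions: 9 (0.5 M in THF, 1.1 equiv), THF, −78 °C; aq NH4Cl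
Reagents that add atoms: none
Why: 1,2-Addition of an alkynyl Grignard reagent to an aldehyde, which at −78 °C should outrun both ester attack and conjugate addition; the new carbinol centre forms without control as a racemate (acceptable because step 10 erases it), and the E geometry keeps the alkoxide away from the ester so no butenolide can form.

Step 5
Reactants: 11 methyl orsellinate (methyl 2,4-dihydroxy-6-methylbenzoate)
Product: 12 methyl 2-hydroxy-4-methoxy-6-methylbenzoate
Conditions: MeI (1.05 equiv), K2CO3 (1.1 equiv), acetone, rt → 40 °C
Reagents that add atoms: methyl iodide, CI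
Why: Williamson ether synthesis made regioselective by the hydrogen bond that ties the C2 hydroxyl to the ester carbonyl, so one equivalent of MeI should react at the free and more acidic C4 hydroxyl.

Step 6
Reactants: 12 methyl 2-hydroxy-4-methoxy-6-methylbenzoate
Product: 13 methyl 2-benzyloxy-4-methoxy-6-methylbenzoate
Conditions: BnBr, K2CO3, DMF, 60 °C
Reagents that add atoms: benzyl bromide, BrCc1ccccc1
Why: Williamson benzylation in warm DMF overcomes the chelation of the remaining phenol, and the benzyl group keeps this oxygen out of the later methylation, leaves the migrating carbonyl oxygen free of a hydrogen bond, and departs together with the benzyl ester in the last step.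

Step 7
Reactants: 13 methyl 2-benzyloxy-4-methoxy-6-methylbenzoate; 14 1-iodohexane
Product: 16 methyl 2-benzyloxy-6-heptyl-4-methoxybenzoate, via lithiated toluate 15 (not isolated)
Conditions: LDA (commercial solution, 1.1 equiv), THF, −78 °C; then 14, DMPU, −78 → 0 °C
Reagents that add atoms: none
Why: Lateral lithiation of an ortho-toluate followed by SN2 alkylation, in which the ester acidifies the ortho methyl group far more than the benzyl ether methylene and DMPU speeds capture by the primary iodide, turning the C1 side chain into the C7 chain.

Step 8
Reactants: 16 methyl 2-benzyloxy-6-heptyl-4-methoxybenzoate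
Product: 17 2-benzyloxy-6-heptyl-4-methoxybenzoic acid
Conditions: KOH, DMSO/H2O (4:1), 100 °C; then 1 M aq HCl
Reagents that add atoms: potassium hydroxide, [K+].[OH-]
Why: Saponification of a di-ortho-substituted benzoate, which needs the poorly solvated hydroxide and the heat that aqueous DMSO provides and which leaves both aryl ethers untouched.

Step 9
Reactants: 10 rac-benzyl (E)-4-hydroxy-3-pentylhex-2-en-5-ynoate; 17 2-benzyloxy-6-heptyl-4-methoxybenzoic acid
Product: 19 rac-benzyl (E)-4-(2-benzyloxy-6-heptyl-4-methoxybenzoyloxy)-3-pentylhex-2-en-5-ynoate (R enantiomer drawn), via alkoxyphosphonium carboxylate 18 (not isolated)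
Conditions: PPh3, DIAD, toluene, 0 °C → rt
Reagents that add atoms: none
Why: Mitsunobu esterification, in which the carboxylate of 17 displaces the phosphonium-activated oxygen at the carbinol carbon (SN2 with inversion, immaterial for a racemate), so the hindered ring A carbonyl is never attacked, no amine base is present to isomerise the γ-oxygenated enoate, and elimination cannot compete because the carbinol carbon has no adjacent sp3 C–H.

Step 10
Reactants: 19 rac-benzyl (E)-4-(2-benzyloxy-6-heptyl-4-methoxybenzoyloxy)-3-pentylhex-2-en-5-ynoate; 20 carbon monoxide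
Product: 23 benzyl 4-(2-benzyloxy-6-heptyl-4-methoxybenzoyloxy)-2-hydroxy-6-pentylbenzoate, via dienylketene 21 (not isolated), via cyclohexadienone 22 (not isolated)
Conditions: [Rh(CO)2Cl]2 (5 mol %), CO (50 bar), 1,2-dichloroethane, 80 °C (autoclave)
Reagents that add atoms: none
Why: Monovalent rhodium activates the terminal alkyne, the ester carbonyl oxygen of 19 attacks the internal alkyne carbon (5-exo), and opening of the resulting dioxolenium leaves the aroyloxy group on that carbon (O–C4') and a rhodium vinylcarbene at the former terminal carbon, which CO converts into dienylketene 21 or the equivalent acyl rhodacycle. Ring B closes by six-electron electrocyclisation of 21 (or reductive elimination from the rhodacycle), joining the CO carbon C2' to the acrylate α-carbon C1', and dienone 22, a cyclic β-keto ester, should enolise irreversibly to phenol 23. The reaction type is the known rhodium-catalysed (5+1) cycloaddition of 3-acyloxy-1,4-enynes and CO to resorcinol monoesters, to which this substrate adds an electron-poor alkene terminus and a di-ortho-substituted migrating aroyl group. No stereocentre is created, since the carbinol centre of 19 becomes C5'–H and the sp3 carbon of 22 is lost on tautomerisation. The step needs 1,2- rather than 1,3-acyloxy migration, which the unsubstituted alkyne terminus secures, and carbonylation rather than Rautenstrauch-type five-ring closure, which CO pressure and the poorly nucleophilic acceptor alkene favour. The E alkene puts hydrogen inside and the benzyl ester outside the closing triene, and the electron-rich ring A makes its carbonyl oxygen a good internal nucleophile while its ortho groups stay remote from the two reacting oxygens.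

Step 11
Reactants: 23 benzyl 4-(2-benzyloxy-6-heptyl-4-methoxybenzoyloxy)-2-hydroxy-6-pentylbenzoate
Product: 24 benzyl 4-(2-benzyloxy-6-heptyl-4-methoxybenzoyloxy)-2-methoxy-6-pentylbenzoate
Conditions: MeI, K2CO3, DMF, rt
Reagents that add atoms: methyl iodide, CI
Why: Williamson methylation of the only free phenol, during which the depside ester should survive because the two ortho substituents of ring A shield its carbonyl from phenoxide or carbonate.

Step 12
Reactants: 24 benzyl 4-(2-benzyloxy-6-heptyl-4-methoxybenzoyloxy)-2-methoxy-6-pentylbenzoate
Product: 25 4-(6-heptyl-2-hydroxy-4-methoxybenzoyloxy)-2-methoxy-6-pentylbenzoic acid (target)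
Conditions: H2 (1 atm), 10% Pd/C, EtOAc, rt
Reagents that add atoms: none
Why: Catalytic hydrogenolysis cleaves both benzylic C–O bonds (ring A ether and ring B ester) in one neutral operation that leaves the aryl ester, the methyl ethers and the arenes intact.

Compound list
1 | methyl dimethoxyacetate | COC(OC)C(=O)OC | starting material
2 | pentylmagnesium bromide | CCCCC[Mg]Br | starting material
3 | bromomagnesium hemiketalate of 1 and 2 (racemic, one enantiomer drawn) | CCCCC[C@@](OC)(O[Mg]Br)C(OC)OC | intermediate (not isolated)
4 | 1,1-dimethoxyheptan-2-one | CCCCCC(=O)C(OC)OC | intermediate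
5 | benzyl 2-(diethoxyphosphoryl)acetate | CCOP(=O)(OCC)CC(=O)OCc1ccccc1 | starting material
6 | sodium salt of the carbanion of 5 | [Na+].CCOP(=O)(OCC)[CH-]C(=O)OCc1ccccc1 | intermediate (not isolated)
7 | benzyl (E)-3-(dimethoxymethyl)oct-2-enoate | COC(OC)/C(CCCCC)=C/C(=O)OCc1ccccc1 | intermediate
8 | benzyl (E)-3-formyloct-2-enoate | O=C/C(CCCCC)=C/C(=O)OCc1ccccc1 | intermediate
9 | ethynylmagnesium bromide | C#C[Mg]Br | starting material
10 | rac-benzyl (E)-4-hydroxy-3-pentylhex-2-en-5-ynoate (S enantiomer drawn) | O[C@@H](C#C)/C(CCCCC)=C/C(=O)OCc1ccccc1 | intermediate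
11 | methyl orsellinate | Cc1cc(O)cc(O)c1C(=O)OC | starting material
12 | methyl 2-hydroxy-4-methoxy-6-methylbenzoate | Cc1cc(OC)cc(O)c1C(=O)OC | intermediate
13 | methyl 2-benzyloxy-4-methoxy-6-methylbenzoate | Cc1cc(OC)cc(OCc2ccccc2)c1C(=O)OC | intermediate
14 | 1-iodohexane | CCCCCCI | starting material
15 | benzylic lithium derivative of 13 | [Li]Cc1cc(OC)cc(OCc2ccccc2)c1C(=O)OC | intermediate (not isolated)
16 | methyl 2-benzyloxy-6-heptyl-4-methoxybenzoate | CCCCCCCc1cc(OC)cc(OCc2ccccc2)c1C(=O)OC | intermediate
17 | 2-benzyloxy-6-heptyl-4-methoxybenzoic acid | CCCCCCCc1cc(OC)cc(OCc2ccccc2)c1C(=O)O | intermediate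
18 | triphenylphosphonium ether of 10 paired with the carboxylate of 17 (racemic, one enantiomer drawn) | c1ccccc1[P+](c1ccccc1)(c1ccccc1)O[C@@H](C#C)/C(CCCCC)=C/C(=O)OCc1ccccc1.CCCCCCCc1cc(OC)cc(OCc2ccccc2)c1C(=O)[O-] | intermediate (not isolated)
19 | rac-benzyl (E)-4-(2-benzyloxy-6-heptyl-4-methoxybenzoyloxy)-3-pentylhex-2-en-5-ynoate (R enantiomer drawn) | CCCCCCCc1cc(OC)cc(OCc2ccccc2)c1C(=O)O[C@H](C#C)/C(CCCCC)=C/C(=O)OCc1ccccc1 | intermediate
20 | carbon monoxide | [C-]#[O+] | starting material
21 | benzyl (2E,4E)-5-(2-benzyloxy-6-heptyl-4-methoxybenzoyloxy)-7-oxo-3-pentylhepta-2,4,6-trienoate | CCCCCCCc1cc(OC)cc(OCc2ccccc2)c1C(=O)O/C(C=C=O)=C/C(CCCCC)=C/C(=O)OCc1ccccc1 | intermediate (not isolated)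
22 | benzyl 4-(2-benzyloxy-6-heptyl-4-methoxybenzoyloxy)-2-oxo-6-pentylcyclohexa-3,5-diene-1-carboxylate (racemic, one enantiomer drawn) | CCCCCCCc1cc(OC)cc(OCc2ccccc2)c1C(=O)OC1=CC(=O)[C@H](C(=O)OCc2ccccc2)C(CCCCC)=C1 | intermediate (not isolated)
23 | benzyl 4-(2-benzyloxy-6-heptyl-4-methoxybenzoyloxy)-2-hydroxy-6-pentylbenzoate | CCCCCCCc1cc(OC)cc(OCc2ccccc2)c1C(=O)Oc1cc(CCCCC)c(C(=O)OCc2ccccc2)c(O)c1 | intermediate
24 | benzyl 4-(2-benzyloxy-6-heptyl-4-methoxybenzoyloxy)-2-methoxy-6-pentylbenzoate | CCCCCCCc1cc(OC)cc(OCc2ccccc2)c1C(=O)Oc1cc(CCCCC)c(C(=O)OCc2ccccc2)c(OC)c1 | intermediate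
25 | 4-(6-heptyl-2-hydroxy-4-methoxybenzoyloxy)-2-methoxy-6-pentylbenzoic acid (CNP0341430.0) | CCCCCCCc1cc(OC)cc(O)c1C(=O)Oc1cc(CCCCC)c(C(=O)O)c(OC)c1 | target

Total step count: 12. Longest linear sequence: 8 steps (steps 1–4 or steps 5–8, then steps 9–12).

Steps most likely to fail

Step 10. The shift of the bulky aroyloxy group may be slow. The carbene may also be consumed before carbonylation, through five-ring closure, a 1,3-shift to an allenyl ester or alkyne oligomerisation, because the acceptor-substituted alkene is unproven as a terminus.
- The fallback gives up ring construction for a classical depside esterification on a preformed ring B. It sets out from acid 17 and returns to the route at 23.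
- Purchased olivetolic acid F1 is alkylated at the carboxylate only (BnBr, KHCO3, DMF, rt) to give benzyl olivetolate F2.
- Acid 17 and F2 are then condensed with trifluoroacetic anhydride in toluene at rt.
- The mixed anhydride should acylate only the unchelated C4' hydroxyl, because the C2' hydroxyl is locked by its hydrogen bond to the benzyl ester. Compound 23 is reached directly and steps 11 and 12 follow unchanged.

Step 9. Displacement at the crowded, doubly activated carbinol carbon may be sluggish, may leak into attack at the alkyne terminus, or may lose the activated acid to acylation of the hydrazide.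
- The fallback forms the acyl C–O bond instead of the alkyl C–O bond. It sets out from 17 and returns at 19.
- Acid 17 is converted with oxalyl chloride and catalytic DMF (CH2Cl2, 0 °C → rt) into 2-benzyloxy-6-heptyl-4-methoxybenzoyl chloride F3.
- F3 acylates alcohol 10 (Et3N, catalytic DMAP, CH2Cl2, 0 °C).
- The electron-rich acid chloride should react through an acylpyridinium or acylium-like species that tolerates the ortho groups.
- Retention at the carbinol carbon gives the same racemate 19.

Step 7. Self-condensation of the lithiated toluate with unreacted ester may outrun the slow SN2 reaction on an unactivated primary iodide.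
- The fallback uses an activated electrophile followed by a chemoselective saturation. It sets out from 13 and returns at 16.
- Compound 13 is lithiated as before and quenched at −78 °C with purchased (E)-1-bromohex-2-ene F4. This gives methyl 2-benzyloxy-6-[(E)-hept-3-en-1-yl]-4-methoxybenzoate F5.
- The isolated alkene of F5 is reduced with diimide (TsNHNH2, NaOAc, aqueous THF, reflux), which touches neither the benzyl ether nor the ester.

Further compounds
F1 | step 10 | olivetolic acid (2,4-dihydroxy-6-pentylbenzoic acid, purchased) | CCCCCc1cc(O)cc(O)c1C(=O)O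
F2 | step 10 | benzyl olivetolate (benzyl 2,4-dihydroxy-6-pentylbenzoate) | CCCCCc1cc(O)cc(O)c1C(=O)OCc1ccccc1
F3 | step 9 | 2-benzyloxy-6-heptyl-4-methoxybenzoyl chloride | CCCCCCCc1cc(OC)cc(OCc2ccccc2)c1C(=O)Cl
F4 | step 7 | (E)-1-bromohex-2-ene (purchased) | CCC/C=C/CBr
F5 | step 7 | methyl 2-benzyloxy-6-[(E)-hept-3-en-1-yl]-4-methoxybenzoate | CCC/C=C/CCc1cc(OC)cc(OCc2ccccc2)c1C(=O)OC
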